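**Plan**

- Target as read: 2,3-cis-(2R,3R)-2,3-dihydrobenzofuran with an isovalerate on the C3 oxygen, a 1-formylvinyl group on C2 and an (S)-1-(senecioyloxy)ethyl group on C5.
- Cuts: first the two ester C–O bonds and the aldehyde oxidation level of the C2 side arm, then the C2–C3 bond of ring B (O1, C2, C3, C3a, C7a), then the C–B bond and the O1–CH2 ether bond.
- Enabling feature: in ring B the oxygen on C3 is homoallylic to the C=CH2 alkene carried by C2, and C2 itself bears O1. A formyl carbon (C3) and the oxygen-bearing end of an aryloxyallyl boron unit (C2) give exactly this array, with O1–C7a–C3a as the tether.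
- Forward: ring A is bought as methyl 5-acetylsalicylate. O-methallylation, side-chain reduction and silylation, ester reduction, metalation–borylation of the allyl ether and oxidation give the formyl (Z)-allylboronate. Ring B then closes by C2–C3 bond formation, and two acylations plus a two-stage oxidation of the isopropenyl methyl finish the route.
- Stereochemistry: the side-chain (S) centre comes from ruthenium-catalysed asymmetric transfer hydrogenation, the cis C2/C3 relationship from the Z enol ether through a chair transition state, and 2R,3R from a chiral phosphoric acid.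

Key step: step 7

Assumption: the uncatalysed ring closure of the aldehyde made in step 6 is taken to be slow at 0 °C and below, because pinacol (Z)-γ-oxyallylboronates add only sluggishly to aldehydes without acid; the aldehyde is therefore prepared cold and handed on at once.

**Route**

Step 1
Reactants: 1 methyl 5-acetyl-2-hydroxybenzoate; 2 3-chloro-2-methylprop-1-ene
Product: 3 methyl 5-acetyl-2-[(2-methylprop-2-en-1-yl)oxy]benzoate
Conditions: K2CO3, KI (cat.), DMF, 60 °C
Reagents that add atoms: none
Why: Williamson ether synthesis, the potassium phenoxide displacing the allylic chloride (SN2, helped by in situ halide exchange) without touching ketone or ester.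

Step 2
Reactants: 3 methyl 5-acetyl-2-(methallyloxy)benzoate
Product: 4 methyl 5-[(1S)-1-hydroxyethyl]-2-[(2-methylprop-2-en-1-yl)oxy]benzoate
Conditions: RuCl[(S,S)-TsDPEN](p-cymene) (1 mol%), HCO2H–Et3N (5:2), 30 °C
Reagents that add atoms: none
Why: Noyori–Ikariya asymmetric transfer hydrogenation of an aryl methyl ketone, in which the (S,S)-diamine ruthenium hydride transfers hydride and proton in an outer-sphere six-membered transition state steered by the arene CH/π contact and so gives the (S)-1-arylethanol, leaving ester and isolated alkene untouched.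

Step 3
Reactants: 4 (S)-hydroxy ester
Product: 5 methyl 5-[(1S)-1-{[tert-butyl(dimethyl)silyl]oxy}ethyl]-2-[(2-methylprop-2-en-1-yl)oxy]benzoate
Conditions: TBSCl, imidazole, DMF, rt
Reagents that add atoms: tert-butyl(chloro)dimethylsilane (TBSCl), CC(C)(C)[Si](C)(C)Cl
Why: Standard imidazole-mediated silylation of a secondary alcohol, giving an ether that should withstand hydride, organolithium and mild acid in the following steps.

Step 4
Reactants: 5 silyl ether ester
Product: 6 {5-[(1S)-1-{[tert-butyl(dimethyl)silyl]oxy}ethyl]-2-[(2-methylprop-2-en-1-yl)oxy]phenyl}methanol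
Conditions: LiAlH4, THF, 0 °C
Reagents that add atoms: none
Why: Hydride reduction of the methyl ester to the primary benzylic alcohol, with silyl ether, allyl ether and stereocentre inert.

Step 5
Reactants: 6 benzylic alcohol; 7 2-isopropoxy-4,4,5,5-tetramethyl-1,3,2-dioxaborolane
Product: 9 {5-[(1S)-1-{[tert-butyl(dimethyl)silyl]oxy}ethyl]-2-{[(1Z)-2-methyl-3-(4,4,5,5-tetramethyl-1,3,2-dioxaborolan-2-yl)prop-1-en-1-yl]oxy}phenyl}methanol, via dilithiated Z-oxyallyl intermediate 8 (not isolated)
Conditions: s-BuLi (2.2 equiv), THF, −78 °C; then 7 (2.5 equiv), −78 °C; aq NH4Cl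
Reagents that add atoms: none
Why: α-Metalation of an allyl aryl ether followed by electrophilic borylation: the first equivalent of base stores the hydroxyl as its lithium alkoxide, the second removes one of the OCH2 protons (allylic and α to aryloxy, the most acidic C–H) to give an oxyallyllithium in which lithium bridges O1 and the γ-carbon and thereby fixes the Z geometry, and the borate traps this γ-terminus, loss of isopropoxide from the ate complex leaving the (Z)-γ-aryloxyallyl pinacol boronate.

Step 6
Reactants: 9 hydroxy (Z)-allylboronate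
Product: 10 5-[(1S)-1-{[tert-butyl(dimethyl)silyl]oxy}ethyl]-2-{[(1Z)-2-methyl-3-(4,4,5,5-tetramethyl-1,3,2-dioxaborolan-2-yl)prop-1-en-1-yl]oxy}benzaldehyde
Conditions: DMP, NaHCO3, CH2Cl2, 0 °C; cold filtration through a silica plug, used at once
Reagents that add atoms: none
Why: Dess–Martin oxidation of a primary benzylic alcohol, chosen because the buffered, non-aqueous, cold conditions should tolerate the enol ether and the allylboronate and deliver the aldehyde free of acid.

Step 7
Reactants: 10 formyl (Z)-γ-aryloxyallyl boronate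
Product: 12 (2R,3R)-5-[(1S)-1-{[tert-butyl(dimethyl)silyl]oxy}ethyl]-2-(prop-1-en-2-yl)-2,3-dihydro-1-benzofuran-3-ol (2,3-cis), via cyclic pinacol borate 11 (not isolated)
Conditions: (S)-TRIP [(S)-3,3′-bis(2,4,6-triisopropylphenyl)-1,1′-binaphthalene-2,2′-diyl hydrogen phosphate] (10 mol%), 4 Å MS, toluene, −30 °C; then aq NaHCO3
Reagents that add atoms: none
Why: Proposed new method: boron binds the formyl oxygen and C2, the oxygen-bearing γ-carbon of the allylboronate, adds to C3 through a six-membered chair with allyl transposition, so that the C=CH2 alkene appears on C2 while the phosphoric acid bridges a pinacol oxygen (P–OH) and the formyl hydrogen (P=O). The closest known reactions are the syn-selective additions of (Z)-γ-alkoxyallylboronates to aldehydes, thermal ring-closing allylborations of ω-formyl allylboronates, and chiral phosphoric acid catalysed allylboration with pinacol boronates, none of which combines the tether with catalyst control. The new ring (ring B) is formed by 5-exo-trig closure, C2 attacking the formyl carbon whose C=O stays outside the O1–C2–C3–C3a–C7a ring. The cis relationship of C2 and C3 follows from the Z enol ether, because in the chair a Z-configured γ-substituent (O1) must sit axial while the arene takes the equatorial site, and the absolute configuration (2R,3R) from the (S) acid, selected because the (R) acid sends allyl groups to the Re face of aryl aldehydes whereas 3R here requires Si-face attack. The step needs catalyst control over a substrate whose only stereocentre is remote, so the catalysed closure must outrun the uncatalysed one; the low temperature, the sluggishness of pinacol (Z)-γ-oxyallylboronates without acid and the free formyl C–H for the second catalyst contact should secure this, while the fixed Z geometry and the short O1–C7a–C3a tether secure cis. Mild bicarbonate hydrolysis of borate 11 releases the cis-3-ol before it can dehydrate to the benzofuran.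

Step 8
Reactants: 12 cis-(2R,3R)-3-ol
Product: 13 (2R,3R)-5-[(1S)-1-{[tert-butyl(dimethyl)silyl]oxy}ethyl]-2-(prop-1-en-2-yl)-2,3-dihydro-1-benzofuran-3-yl 3-methylbutanoate
Conditions: isovaleryl chloride, pyridine, DMAP (cat.), CH2Cl2, 0 °C
Reagents that add atoms: 3-methylbutanoyl chloride (isovaleryl chloride), CC(C)CC(=O)Cl
Why: DMAP-catalysed O-acylation of the secondary benzylic alcohol, which leaves the C3–O bond intact (retention) and, being cold and buffered, should avoid ionisation or elimination to the benzofuran.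

Step 9
Reactants: 13 C3 isovalerate silyl ether
Product: 14 (2R,3R)-5-[(1S)-1-hydroxyethyl]-2-(prop-1-en-2-yl)-2,3-dihydro-1-benzofuran-3-yl 3-methylbutanoate
Conditions: HF·pyridine, pyridine, THF, 0 °C to rt
Reagents that add atoms: none
Why: Fluoride-driven desilylation that cleaves Si–O and not C–O, the pyridine buffer keeping the medium too weakly acidic to ionise the p-alkoxybenzylic carbinol or the C3 ester and too weakly basic to cause elimination or acyl loss.

Step 10
Reactants: 14 side-chain alcohol
Product: 15 (1S)-1-[(2R,3R)-3-[(3-methylbutanoyl)oxy]-2-(prop-1-en-2-yl)-2,3-dihydro-1-benzofuran-5-yl]ethyl 3-methylbut-2-enoate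
Conditions: 3-methylbut-2-enoic acid, DCC, DMAP (cat.), CH2Cl2, 0 °C to rt
Reagents that add atoms: 3-methylbut-2-enoic acid (senecioic acid), CC(C)=CC(=O)O
Why: Steglich esterification (carbodiimide activation, DMAP acyl transfer) acylates the secondary alcohol at oxygen with retention, the free acid being used instead of its chloride to avoid vinylketene formation and deconjugation of the enoate.

Step 11
Reactants: 15 diester with isopropenyl group
Product: 16 (1S)-1-[(2R,3R)-2-(3-hydroxyprop-1-en-2-yl)-3-[(3-methylbutanoyl)oxy]-2,3-dihydro-1-benzofuran-5-yl]ethyl 3-methylbut-2-enoate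
Conditions: SeO2 (cat.), t-BuOOH, CH2Cl2, rt
Reagents that add atoms: tert-butyl hydroperoxide, CC(C)(C)OO (the new oxygen, relayed by catalytic SeO2, O=[Se]=O)
Why: Riley allylic oxidation, in which an ene reaction at the 1,1-disubstituted alkene and a [2,3]-sigmatropic shift return the alkene to its place and hydroxylate the methyl group, preferred over the C2 methine, while the electron-poor senecioate alkene should be much slower in the ene step.

Step 12
Reactants: 16 primary allylic alcohol
Product: 17 (1S)-1-[(2R,3R)-3-[(3-methylbutanoyl)oxy]-2-(3-oxoprop-1-en-2-yl)-2,3-dihydro-1-benzofuran-5-yl]ethyl 3-methylbut-2-enoate (CNP0325942.1)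
Conditions: DMP, NaHCO3, CH2Cl2, 0 °C
Reagents that add atoms: none
Why: Dess–Martin oxidation of the primary allylic alcohol to the enal under buffered, base-free conditions that should avoid β-elimination of the C3 ester toward the benzofuran and leave all three stereocentres untouched.

**Compound list**

1 | methyl 5-acetyl-2-hydroxybenzoate | COC(=O)c1cc(C(C)=O)ccc1O | starting material
2 | 3-chloro-2-methylprop-1-ene | C=C(C)CCl | starting material
3 | methyl 5-acetyl-2-[(2-methylprop-2-en-1-yl)oxy]benzoate | COC(=O)c1cc(C(C)=O)ccc1OCC(C)=C | intermediate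
4 | methyl 5-[(1S)-1-hydroxyethyl]-2-[(2-methylprop-2-en-1-yl)oxy]benzoate | COC(=O)c1cc([C@H](C)O)ccc1OCC(C)=C | intermediate
5 | methyl 5-[(1S)-1-{[tert-butyl(dimethyl)silyl]oxy}ethyl]-2-[(2-methylprop-2-en-1-yl)oxy]benzoate | COC(=O)c1cc([C@H](C)O[Si](C)(C)C(C)(C)C)ccc1OCC(C)=C | intermediate
6 | {5-[(1S)-1-{[tert-butyl(dimethyl)silyl]oxy}ethyl]-2-[(2-methylprop-2-en-1-yl)oxy]phenyl}methanol | OCc1cc([C@H](C)O[Si](C)(C)C(C)(C)C)ccc1OCC(C)=C | intermediate
7 | 2-isopropoxy-4,4,5,5-tetramethyl-1,3,2-dioxaborolane | CC(C)OB1OC(C)(C)C(C)(C)O1 | starting material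
8 | lithium {5-[(1S)-1-{[tert-butyl(dimethyl)silyl]oxy}ethyl]-2-{[(1Z)-3-lithio-2-methylprop-1-en-1-yl]oxy}phenyl}methanolate | [Li]OCc1cc([C@H](C)O[Si](C)(C)C(C)(C)C)ccc1O/C=C(/C)C[Li] | intermediate
9 | {5-[(1S)-1-{[tert-butyl(dimethyl)silyl]oxy}ethyl]-2-{[(1Z)-2-methyl-3-(4,4,5,5-tetramethyl-1,3,2-dioxaborolan-2-yl)prop-1-en-1-yl]oxy}phenyl}methanol | OCc1cc([C@H](C)O[Si](C)(C)C(C)(C)C)ccc1O/C=C(/C)CB2OC(C)(C)C(C)(C)O2 | intermediate
10 | 5-[(1S)-1-{[tert-butyl(dimethyl)silyl]oxy}ethyl]-2-{[(1Z)-2-methyl-3-(4,4,5,5-tetramethyl-1,3,2-dioxaborolan-2-yl)prop-1-en-1-yl]oxy}benzaldehyde | O=Cc1cc([C@H](C)O[Si](C)(C)C(C)(C)C)ccc1O/C=C(/C)CB2OC(C)(C)C(C)(C)O2 | intermediate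
11 | 2-{[(2R,3R)-5-[(1S)-1-{[tert-butyl(dimethyl)silyl]oxy}ethyl]-2-(prop-1-en-2-yl)-2,3-dihydro-1-benzofuran-3-yl]oxy}-4,4,5,5-tetramethyl-1,3,2-dioxaborolane | C=C(C)[C@H]1Oc2ccc([C@H](C)O[Si](C)(C)C(C)(C)C)cc2[C@H]1OB3OC(C)(C)C(C)(C)O3 | intermediate
12 | (2R,3R)-5-[(1S)-1-{[tert-butyl(dimethyl)silyl]oxy}ethyl]-2-(prop-1-en-2-yl)-2,3-dihydro-1-benzofuran-3-ol | C=C(C)[C@H]1Oc2ccc([C@H](C)O[Si](C)(C)C(C)(C)C)cc2[C@H]1O | intermediate
13 | (2R,3R)-5-[(1S)-1-{[tert-butyl(dimethyl)silyl]oxy}ethyl]-2-(prop-1-en-2-yl)-2,3-dihydro-1-benzofuran-3-yl 3-methylbutanoate | C=C(C)[C@H]1Oc2ccc([C@H](C)O[Si](C)(C)C(C)(C)C)cc2[C@H]1OC(=O)CC(C)C | intermediate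
14 | (2R,3R)-5-[(1S)-1-hydroxyethyl]-2-(prop-1-en-2-yl)-2,3-dihydro-1-benzofuran-3-yl 3-methylbutanoate | C=C(C)[C@H]1Oc2ccc([C@H](C)O)cc2[C@H]1OC(=O)CC(C)C | intermediate
15 | (1S)-1-[(2R,3R)-3-[(3-methylbutanoyl)oxy]-2-(prop-1-en-2-yl)-2,3-dihydro-1-benzofuran-5-yl]ethyl 3-methylbut-2-enoate | C=C(C)[C@H]1Oc2ccc([C@H](C)OC(=O)C=C(C)C)cc2[C@H]1OC(=O)CC(C)C | intermediate
16 | (1S)-1-[(2R,3R)-2-(3-hydroxyprop-1-en-2-yl)-3-[(3-methylbutanoyl)oxy]-2,3-dihydro-1-benzofuran-5-yl]ethyl 3-methylbut-2-enoate | C=C(CO)[C@H]1Oc2ccc([C@H](C)OC(=O)C=C(C)C)cc2[C@H]1OC(=O)CC(C)C | intermediate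
17 | (1S)-1-[(2R,3R)-3-[(3-methylbutanoyl)oxy]-2-(3-oxoprop-1-en-2-yl)-2,3-dihydro-1-benzofuran-5-yl]ethyl 3-methylbut-2-enoate | C=C(C=O)[C@H]1Oc2ccc([C@H](C)OC(=O)C=C(C)C)cc2[C@H]1OC(=O)CC(C)C | target

**Step count and risks**

Total step count: 12. Longest linear sequence: 12 steps (1 to 17).

Steps most likely to fail:

Step 7 (proposed new method). The facial selectivity may be poor: if the uncatalysed closure of 10 competes with the acid-bound pathway, or if the intermolecular catalyst model does not carry over to the tethered chair, both cis diastereomers form and they differ only at a remote centre. Should only the sense be reversed, the (R) acid would be used. Fallback with known chemistry, setting out from 10 and rejoining at 13: 10 is left to close thermally in toluene without acid, the established cis-selective course of a Z allylboronate. This should give cyclic borate 11 together with its ring-epimeric 2S,3S borate F1, hydrolysed on work-up to 12 and the 2S,3S alcohol F2. The mixture is then submitted to an acylative kinetic resolution with isovaleric anhydride, iPr2NEt and the benzotetramisole enantiomer that acylates the 3R alcohol, in CHCl3 at 0 °C. The (S) catalyst is expected by analogy with 1-arylalkanols, to be confirmed on a test scale. Only 12 should be converted, directly into isovalerate 13, and unreacted F2 is removed by chromatography.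

Step 5. The metalation–borylation on the unprotected hydroxy ether may stall or go astray: the lithium alkoxide can slow or misdirect the α-metalation toward ring or benzylic lithiation, borate can be consumed at oxygen, and the hydroxy boronate may be lost on purification. Fallback, setting out from 6 and rejoining at 10: the carbonyl carbon is carried at the aldehyde level. MnO2 (CH2Cl2, rt) should give 5-[(1S)-1-{[tert-butyl(dimethyl)silyl]oxy}ethyl]-2-[(2-methylprop-2-en-1-yl)oxy]benzaldehyde F3. LiN(Me)CH2CH2NMe2 (THF, −78 to −20 °C) masks it in the flask as the lithium α-amino alkoxide F4. s-BuLi (−78 °C) then gives the Z-oxyallyllithium F5, 7 converts it into the boronate amino alkoxide F6, and cold aqueous NH4Cl releases the amine and thereby aldehyde 10. Compound 9 is bypassed and no oxidant meets the boronate.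

Step 11. The allylic oxidation may attack the wrong site (the γ-methyl groups of the senecioate or the C2 methine) or over-oxidise, giving mixtures that are hard to separate at this late stage. Fallback, setting out from 13 and rejoining at 17: the oxidation is done before the senecioate exists. SeO2 (cat.)/t-BuOOH on 13 should give the allylic alcohol F7, DMP/NaHCO3 the silyl-protected enal F8, and buffered HF·pyridine the hydroxy enal F9. Steglich esterification of F9 with 3-methylbut-2-enoic acid (DCC, DMAP cat., CH2Cl2, 0 °C) then gives 17. This order is kept in reserve because the last acylation has to be run on the elimination-prone enal.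

Further compounds
F1 | step 7 | 2-{[(2S,3S)-5-[(1S)-1-{[tert-butyl(dimethyl)silyl]oxy}ethyl]-2-(prop-1-en-2-yl)-2,3-dihydro-1-benzofuran-3-yl]oxy}-4,4,5,5-tetramethyl-1,3,2-dioxaborolane | C=C(C)[C@@H]1Oc2ccc([C@H](C)O[Si](C)(C)C(C)(C)C)cc2[C@@H]1OB3OC(C)(C)C(C)(C)O3
F2 | step 7 | (2S,3S)-5-[(1S)-1-{[tert-butyl(dimethyl)silyl]oxy}ethyl]-2-(prop-1-en-2-yl)-2,3-dihydro-1-benzofuran-3-ol | C=C(C)[C@@H]1Oc2ccc([C@H](C)O[Si](C)(C)C(C)(C)C)cc2[C@@H]1O
F3 | step 5 | 5-[(1S)-1-{[tert-butyl(dimethyl)silyl]oxy}ethyl]-2-[(2-methylprop-2-en-1-yl)oxy]benzaldehyde | O=Cc1cc([C@H](C)O[Si](C)(C)C(C)(C)C)ccc1OCC(C)=C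
F4 | step 5 | lithium {5-[(1S)-1-{[tert-butyl(dimethyl)silyl]oxy}ethyl]-2-[(2-methylprop-2-en-1-yl)oxy]phenyl}{[2-(dimethylamino)ethyl](methyl)amino}methanolate (both epimers at the aminal carbon) | [Li]OC(N(C)CCN(C)C)c1cc([C@H](C)O[Si](C)(C)C(C)(C)C)ccc1OCC(C)=C
F5 | step 5 | lithium {5-[(1S)-1-{[tert-butyl(dimethyl)silyl]oxy}ethyl]-2-{[(1Z)-3-lithio-2-methylprop-1-en-1-yl]oxy}phenyl}{[2-(dimethylamino)ethyl](methyl)amino}methanolate | [Li]OC(N(C)CCN(C)C)c1cc([C@H](C)O[Si](C)(C)C(C)(C)C)ccc1O/C=C(/C)C[Li]
F6 | step 5 | lithium {5-[(1S)-1-{[tert-butyl(dimethyl)silyl]oxy}ethyl]-2-{[(1Z)-2-methyl-3-(4,4,5,5-tetramethyl-1,3,2-dioxaborolan-2-yl)prop-1-en-1-yl]oxy}phenyl}{[2-(dimethylamino)ethyl](methyl)amino}methanolate | [Li]OC(N(C)CCN(C)C)c1cc([C@H](C)O[Si](C)(C)C(C)(C)C)ccc1O/C=C(/C)CB2OC(C)(C)C(C)(C)O2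
F7 | step 11 | (2R,3R)-5-[(1S)-1-{[tert-butyl(dimethyl)silyl]oxy}ethyl]-2-(3-hydroxyprop-1-en-2-yl)-2,3-dihydro-1-benzofuran-3-yl 3-methylbutanoate | C=C(CO)[C@H]1Oc2ccc([C@H](C)O[Si](C)(C)C(C)(C)C)cc2[C@H]1OC(=O)CC(C)C
F8 | step 11 | (2R,3R)-5-[(1S)-1-{[tert-butyl(dimethyl)silyl]oxy}ethyl]-2-(3-oxoprop-1-en-2-yl)-2,3-dihydro-1-benzofuran-3-yl 3-methylbutanoate | C=C(C=O)[C@H]1Oc2ccc([C@H](C)O[Si](C)(C)C(C)(C)C)cc2[C@H]1OC(=O)CC(C)C
F9 | step 11 | (2R,3R)-5-[(1S)-1-hydroxyethyl]-2-(3-oxoprop-1-en-2-yl)-2,3-dihydro-1-benzofuran-3-yl 3-methylbutanoate | C=C(C=O)[C@H]1Oc2ccc([C@H](C)O)cc2[C@H]1OC(=O)CC(C)C
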